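**Plan**

Retrosynthesis cuts, in this order: the terminal CH2OH carbon of the side chain (hydroformylation of a C6-vinyl group), the neopentyl CH2–OAr bond (Mitsunobu reaction with isofraxidin), the C2–H/C3–H bonds (hydrogenation of a C2=C3 alkene), and the two ring bonds C4–C5 and C6–C1 together in one [4+2] operation.
Enabling feature: in the cyclohexane ring, C6(H)–C5(=CMe2) is the imprint of the α,β-bond of a γ,γ-dimethylallenoyl dienophile, whose β,γ-bond survives as the isopropylidene group. C1(Me)(CH2O)–C2(Me)–C3–C4 is the imprint of a 1,1,2-trisubstituted butadiene.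
Forward: dimethylmaleic anhydride gives the (Z)-diene, and a ketene Wittig reaction gives the N-allenoyl oxazolidinone. Their Diels–Alder union builds the only ring that has to be made, together with the quaternary carbon, the C1/C6 pair and the tetrasubstituted alkene. The coumarin rings arrive ready-made with isofraxidin near the end.
Stereochemistry: C6 comes from the (S)-4-benzyloxazolidinone auxiliary. C1 comes from the ring-derived Z geometry of the diene plus endo addition. C2 comes from hydroxyl-directed hydrogenation on the face of the axial C6–CH2OH group.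

Key step: step 8

Remark: ring numbering used in all names is C1 = quaternary carbon (CH3, CH2O), C2 = C–CH3, C3, C4, C5 = C(=CMe2), C6 = CH bearing the side chain. Isofraxidin (7-hydroxy-6,8-dimethoxycoumarin) is assumed to be commercially available.

**Step 1**
Reactants: 1 2,3-dimethylmaleic anhydride
Product: 2 (2Z)-2,3-dimethylbut-2-ene-1,4-diol
Conditions: LiAlH4, Et2O, 0 °C to reflux; aqueous NaOH work-up
Reagents that add atoms: none
Why: Exhaustive LiAlH4 reduction of the cyclic anhydride gives the diol, and the Z geometry of the tetrasubstituted alkene is inherited from the five-membered ring.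

**Step 2**
Reactants: 2 (2Z)-2,3-dimethylbut-2-ene-1,4-diol
Product: 3 (2Z)-4-(tert-butyldimethylsilyloxy)-2,3-dimethylbut-2-en-1-ol
Conditions: NaH (1.0 equiv), THF, rt; then TBSCl (1.0 equiv)
Reagents that add atoms: tert-butyldimethylsilyl chloride, CC(C)(C)[Si](C)(C)Cl
Why: Monosilylation of a symmetrical diol through its poorly soluble monosodium alkoxide favours the mono-TBS ether, and any silyl migration is degenerate because both hydroxyl groups are equivalent.

**Step 3**
Reactants: 3 (2Z)-4-(tert-butyldimethylsilyloxy)-2,3-dimethylbut-2-en-1-ol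
Product: 4 (2Z)-4-(tert-butyldimethylsilyloxy)-2,3-dimethylbut-2-enal
Conditions: activated MnO2, CH2Cl2, rt
Reagents that add atoms: none
Why: MnO2 oxidation of the allylic primary alcohol runs under neutral conditions and should leave the silyl ether and the Z alkene untouched.

**Step 4**
Reactants: 4 (2Z)-4-(tert-butyldimethylsilyloxy)-2,3-dimethylbut-2-enal
Product: 5 tert-butyl{[(2Z)-2,3-dimethylpenta-2,4-dien-1-yl]oxy}dimethylsilane
Conditions: Ph3PCH3Br, n-BuLi, THF, −78 to 0 °C
Reagents that add atoms: methyltriphenylphosphonium bromide, C[P+](c1ccccc1)(c1ccccc1)c1ccccc1.[Br-]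
Why: Wittig methylenation installs the vinyl group without touching the tetrasubstituted Z alkene, so CH2OTBS ends up cis to the vinyl group, which is the "inside" position of the s-cis diene.

**Step 5**
Reactants: 6 (4S)-4-benzyl-1,3-oxazolidin-2-one + 7 bromoacetyl bromide
Product: 8 (4S)-4-benzyl-3-(bromoacetyl)-1,3-oxazolidin-2-one
Conditions: n-BuLi, THF, −78 °C; then 7, −78 to 0 °C
Reagents that add atoms: none
Why: N-Acylation of the lithiated oxazolidinone at the acid bromide end of 7 is much faster than displacement of the alkyl bromide and does not touch the stereocentre of the auxiliary.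

**Step 6**
Reactants: 8 (4S)-4-benzyl-3-(bromoacetyl)-1,3-oxazolidin-2-one
Product: 9 {2-[(4S)-4-benzyl-2-oxo-1,3-oxazolidin-3-yl]-2-oxoethyl}triphenylphosphonium bromide
Conditions: PPh3, toluene, rt to 40 °C; filtration
Reagents that add atoms: triphenylphosphine, c1ccc(cc1)P(c1ccccc1)c1ccccc1
Why: SN2 quaternisation of triphenylphosphine by the activated α-bromo imide gives the phosphonium salt, which should precipitate from toluene.

**Step 7**
Reactants: 9 {2-[(4S)-4-benzyl-2-oxo-1,3-oxazolidin-3-yl]-2-oxoethyl}triphenylphosphonium bromide + 10 isobutyryl chloride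
Product: 12 (4S)-4-benzyl-3-(4-methylpenta-2,3-dienoyl)-1,3-oxazolidin-2-one, via imide-stabilised ylide 11 (not isolated)
Conditions: Et3N (2.2 equiv), CH2Cl2, 0 °C; then 10 dropwise, 0 °C to rt
Reagents that add atoms: none
Why: Triethylamine forms the stabilised ylide 11 and, from 10, dimethylketene, and their Wittig reaction at the ketene carbonyl group is the standard synthesis of allenic acid derivatives.

**Step 8**
Reactants: 5 tert-butyl{[(2Z)-2,3-dimethylpenta-2,4-dien-1-yl]oxy}dimethylsilane + 12 (4S)-4-benzyl-3-(4-methylpenta-2,3-dienoyl)-1,3-oxazolidin-2-one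
Product: 13 (4S)-4-benzyl-3-{[(1S,6R)-1-(tert-butyldimethylsilyloxymethyl)-1,2-dimethyl-5-(propan-2-ylidene)cyclohex-2-en-6-yl]carbonyl}-1,3-oxazolidin-2-one (acyl group cis to the C1 methyl group)
Conditions: Et2AlCl (1.4 equiv), CH2Cl2, −78 to −20 °C; 1 M HCl quench
Reagents that add atoms: none
Why: Et2AlCl forms a cationic aluminium chelate of the two imide carbonyl groups of 12, which lowers the LUMO of the α,β-bond of the allene, and the s-cis conformer of 5 adds to it in a concerted but asynchronous normal-electron-demand [4+2] cycloaddition in which C4–C5 (CH2 terminus of the diene to the central allene carbon) runs ahead of C1–C6. The closest known reaction types are the oxazolidinone-auxiliary Diels–Alder reaction of N-enoyl imides and the Lewis-acid-promoted Diels–Alder reaction of chiral allenic esters at their α,β-bond. The six-membered ring is closed intermolecularly, suprafacially on both components, and the untouched β,γ-bond of the allene is left as the exocyclic isopropylidene group on C5. C6 is set by the auxiliary, because the benzyl group of the (S)-oxazolidinone shields one face of the chelated s-cis allenoyl unit and the diene must add to the opposite (Cα-si) face, and C1 is set relative to C6 by endo addition together with the Z geometry of 5, which places the C1 methyl group "outside" (cis to the endo acyl group) and CH2OTBS "inside" (trans to it). The regioselectivity that is needed is secured by the 1,1-dialkyl terminus of the diene, which puts the largest HOMO coefficient on the free CH2 terminus so that this carbon attacks the electrophilic central allene carbon, and site selectivity for the α,β- over the β,γ-bond follows from conjugation with the chelated carbonyl group. The slim sp carbon of the dienophile and the unsubstituted CH2 terminus leave the crowded bond to the quaternary carbon as the late one, which is what should allow a 1,1,2-trisubstituted diene to react.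

**Step 9**
Reactants: 13 cycloadduct (see step 8)
Product: 14 [(1S,6R)-1-(tert-butyldimethylsilyloxymethyl)-1,2-dimethyl-5-(propan-2-ylidene)cyclohex-2-en-6-yl]methanol
Conditions: LiBH4, H2O (1 equiv), Et2O, 0 °C
Reagents that add atoms: none
Why: Reductive cleavage of the N-acyl oxazolidinone with LiBH4 attacks the exocyclic imide carbonyl group, frees the auxiliary for recovery and should not disturb C6, the alkenes or the silyl ether.

**Step 10**
Reactants: 14 [(1S,6R)-1-(tert-butyldimethylsilyloxymethyl)-1,2-dimethyl-5-(propan-2-ylidene)cyclohex-2-en-6-yl]methanol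
Product: 15 [(1R,2R,6R)-1-(tert-butyldimethylsilyloxymethyl)-1,2-dimethyl-5-(propan-2-ylidene)cyclohexan-6-yl]methanol (C2 methyl cis to CH2OTBS, trans to CH2OH)
Conditions: [Rh(nbd)(dppb)]BF4 (5–10 mol %), H2 (50–60 bar), CH2Cl2, rt
Reagents that add atoms: none
Why: In this hydroxyl-directed homogeneous hydrogenation the cationic Rh(I) catalyst binds the C6–CH2OH group, which is axial because of A(1,3) strain with the isopropylidene group, and delivers H2 to the same face of C2=C3, so that the C2 methyl group is pushed to the opposite face, while the tetrasubstituted alkene is inert to this catalyst.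

**Step 11**
Reactants: 15 [(1R,2R,6R)-1-(tert-butyldimethylsilyloxymethyl)-1,2-dimethyl-5-(propan-2-ylidene)cyclohexan-6-yl]methanol
Product: 16 (1R,2R,6R)-1-(tert-butyldimethylsilyloxymethyl)-1,2-dimethyl-5-(propan-2-ylidene)cyclohexane-6-carbaldehyde
Conditions: TPAP (5 mol %), NMO, 4 Å MS, CH2Cl2, rt
Reagents that add atoms: none
Why: The TPAP/NMO oxidation stops at the aldehyde under nearly neutral conditions, which should avoid epimerisation at C6 and migration of the β,γ-double bond into conjugation.

**Step 12**
Reactants: 16 (1R,2R,6R)-1-(tert-butyldimethylsilyloxymethyl)-1,2-dimethyl-5-(propan-2-ylidene)cyclohexane-6-carbaldehyde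
Product: 17 tert-butyl{[(1R,2R,6R)-6-ethenyl-1,2-dimethyl-5-(propan-2-ylidene)cyclohexyl]methoxy}dimethylsilane
Conditions: Ph3PCH3Br, n-BuLi, THF, −78 to 0 °C
Reagents that add atoms: methyltriphenylphosphonium bromide, C[P+](c1ccccc1)(c1ccccc1)c1ccccc1.[Br-]
Why: Wittig methylenation is fast at low temperature even with hindered aldehydes, so C6 should keep its configuration.

**Step 13**
Reactants: 17 tert-butyl{[(1R,2R,6R)-6-ethenyl-1,2-dimethyl-5-(propan-2-ylidene)cyclohexyl]methoxy}dimethylsilane
Product: 18 [(1R,2R,6R)-6-ethenyl-1,2-dimethyl-5-(propan-2-ylidene)cyclohexyl]methanol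
Conditions: TBAF, THF, rt to 50 °C
Reagents that add atoms: none
Why: Fluoride-induced desilylation is driven by the Si–F bond and leaves both alkenes and all stereocentres untouched.

**Step 14**
Reactants: 18 [(1R,2R,6R)-6-ethenyl-1,2-dimethyl-5-(propan-2-ylidene)cyclohexyl]methanol + 19 isofraxidin (7-hydroxy-6,8-dimethoxy-2H-chromen-2-one)
Product: 20 7-{[(1R,2R,6R)-6-ethenyl-1,2-dimethyl-5-(propan-2-ylidene)cyclohexyl]methoxy}-6,8-dimethoxy-2H-chromen-2-one
Conditions: PPh3, DIAD, THF (ca. 3 M), sonication, rt to 40 °C
Reagents that add atoms: none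
Why: In this Mitsunobu etherification the acidic 7-OH of 19 protonates the betaine and its phenoxide displaces the primary oxyphosphonium group at the CH2 carbon, so no stereocentre is involved, and high concentration with sonication is the known remedy for pairs of a neopentyl alcohol and a 2,6-disubstituted phenol.

**Step 15**
Reactants: 20 7-{[(1R,2R,6R)-6-ethenyl-1,2-dimethyl-5-(propan-2-ylidene)cyclohexyl]methoxy}-6,8-dimethoxy-2H-chromen-2-one
Product: 22 CNP0311605.1 7-{[(1R,2R,6R)-6-(3-hydroxypropyl)-1,2-dimethyl-5-(propan-2-ylidene)cyclohexyl]methoxy}-6,8-dimethoxy-2H-chromen-2-one, via linear aldehyde 21 (not isolated)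
Conditions: Rh(acac)(CO)2 (2 mol %), Xantphos (4 mol %), CO/H2 (1:1, 20 bar), toluene, 70 °C; vent; then NaBH4, MeOH, 0 °C
Reagents that add atoms: carbon monoxide, [C-]#[O+]
Why: Linear-selective Rh/Xantphos hydroformylation should engage only the monosubstituted vinyl group (the tetrasubstituted alkene and the conjugated coumarin C3=C4 bond do not insert, and the branched position is blocked by the crowded C6), and brief NaBH4 reduction of the aldehyde at 0 °C should leave the coumarin lactone intact.

**Compound list**

1 | 2,3-dimethylmaleic anhydride | CC1=C(C)C(=O)OC1=O | starting material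
2 | (2Z)-2,3-dimethylbut-2-ene-1,4-diol | OC/C(C)=C(C)\CO | intermediate
3 | (2Z)-4-(tert-butyldimethylsilyloxy)-2,3-dimethylbut-2-en-1-ol | CC(C)(C)[Si](C)(C)OC/C(C)=C(C)\CO | intermediate
4 | (2Z)-4-(tert-butyldimethylsilyloxy)-2,3-dimethylbut-2-enal | CC(C)(C)[Si](C)(C)OC/C(C)=C(C)\C=O | intermediate
5 | tert-butyl{[(2Z)-2,3-dimethylpenta-2,4-dien-1-yl]oxy}dimethylsilane | CC(C)(C)[Si](C)(C)OC/C(C)=C(C)\C=C | intermediate
6 | (4S)-4-benzyl-1,3-oxazolidin-2-one | O=C1N[C@@H](Cc2ccccc2)CO1 | starting material
7 | bromoacetyl bromide | BrCC(Br)=O | starting material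
8 | (4S)-4-benzyl-3-(bromoacetyl)-1,3-oxazolidin-2-one | BrCC(=O)N1C(=O)OC[C@@H]1Cc1ccccc1 | intermediate
9 | {2-[(4S)-4-benzyl-2-oxo-1,3-oxazolidin-3-yl]-2-oxoethyl}triphenylphosphonium bromide | [Br-].O=C(C[P+](c1ccccc1)(c1ccccc1)c1ccccc1)N1C(=O)OC[C@@H]1Cc1ccccc1 | intermediate
10 | isobutyryl chloride | CC(C)C(Cl)=O | starting material
11 | (4S)-4-benzyl-3-[(triphenyl-λ5-phosphanylidene)acetyl]-1,3-oxazolidin-2-one | O=C(C=P(c1ccccc1)(c1ccccc1)c1ccccc1)N1C(=O)OC[C@@H]1Cc1ccccc1 | intermediate
12 | (4S)-4-benzyl-3-(4-methylpenta-2,3-dienoyl)-1,3-oxazolidin-2-one | CC(C)=C=CC(=O)N1C(=O)OC[C@@H]1Cc1ccccc1 | intermediate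
13 | (4S)-4-benzyl-3-{[(1S,6R)-1-(tert-butyldimethylsilyloxymethyl)-1,2-dimethyl-5-(propan-2-ylidene)cyclohex-2-en-6-yl]carbonyl}-1,3-oxazolidin-2-one | CC(C)(C)[Si](C)(C)OC[C@]1(C)C(C)=CCC(=C(C)C)[C@H]1C(=O)N2C(=O)OC[C@@H]2Cc3ccccc3 | intermediate
14 | [(1S,6R)-1-(tert-butyldimethylsilyloxymethyl)-1,2-dimethyl-5-(propan-2-ylidene)cyclohex-2-en-6-yl]methanol | CC(C)(C)[Si](C)(C)OC[C@]1(C)C(C)=CCC(=C(C)C)[C@H]1CO | intermediate
15 | [(1R,2R,6R)-1-(tert-butyldimethylsilyloxymethyl)-1,2-dimethyl-5-(propan-2-ylidene)cyclohexan-6-yl]methanol | CC(C)(C)[Si](C)(C)OC[C@]1(C)[C@H](C)CCC(=C(C)C)[C@H]1CO | intermediate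
16 | (1R,2R,6R)-1-(tert-butyldimethylsilyloxymethyl)-1,2-dimethyl-5-(propan-2-ylidene)cyclohexane-6-carbaldehyde | CC(C)(C)[Si](C)(C)OC[C@]1(C)[C@H](C)CCC(=C(C)C)[C@H]1C=O | intermediate
17 | tert-butyl{[(1R,2R,6R)-6-ethenyl-1,2-dimethyl-5-(propan-2-ylidene)cyclohexyl]methoxy}dimethylsilane | CC(C)(C)[Si](C)(C)OC[C@]1(C)[C@H](C)CCC(=C(C)C)[C@H]1C=C | intermediate
18 | [(1R,2R,6R)-6-ethenyl-1,2-dimethyl-5-(propan-2-ylidene)cyclohexyl]methanol | OC[C@]1(C)[C@H](C)CCC(=C(C)C)[C@H]1C=C | intermediate
19 | isofraxidin (7-hydroxy-6,8-dimethoxy-2H-chromen-2-one) | COc1cc2ccc(=O)oc2c(OC)c1O | starting material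
20 | 7-{[(1R,2R,6R)-6-ethenyl-1,2-dimethyl-5-(propan-2-ylidene)cyclohexyl]methoxy}-6,8-dimethoxy-2H-chromen-2-one | COc1cc2ccc(=O)oc2c(OC)c1OC[C@]1(C)[C@H](C)CCC(=C(C)C)[C@H]1C=C | intermediate
21 | 3-[(1R,2R,6R)-1-{[(6,8-dimethoxy-2-oxo-2H-chromen-7-yl)oxy]methyl}-1,2-dimethyl-5-(propan-2-ylidene)cyclohexan-6-yl]propanal | COc1cc2ccc(=O)oc2c(OC)c1OC[C@]1(C)[C@H](C)CCC(=C(C)C)[C@H]1CCC=O | intermediate
22 | CNP0311605.1, 7-{[(1R,2R,6R)-6-(3-hydroxypropyl)-1,2-dimethyl-5-(propan-2-ylidene)cyclohexyl]methoxy}-6,8-dimethoxy-2H-chromen-2-one | COc1cc2ccc(=O)oc2c(OC)c1OC[C@]1(C)[C@H](C)CCC(=C(C)C)[C@H]1CCCO | target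

**Step count**

Total step count: 15.
Longest linear sequence: 12 (steps 1–4 and 8–15).

**Steps most likely to fail**

**Step 8.**
- Risk: the stoichiometric aluminium Lewis acid may ionise or oligomerise the electron-rich dienyl silyl ether faster than cycloaddition takes place.
- Risk: the methyl group on C2 of the diene lies under the chelate in the endo arrangement and may erode endo and facial selectivity.
- Fallback (sets out from 5, 7 and 10, returns at 14): stereocontrol is moved from the auxiliary to a mild chiral catalyst. Achiral 1,3-oxazolidin-2-one is N-acylated with 7 to 3-(bromoacetyl)-1,3-oxazolidin-2-one F1 and quaternised with PPh3 to its triphenylphosphonium bromide F2. Treatment with Et3N and 10 then leads through the stabilised ylide F3 to 3-(4-methylpenta-2,3-dienoyl)-1,3-oxazolidin-2-one F4. This imide and 5 are combined under catalysis by the cationic copper(II) complex of (R,R)-tert-butyl-bis(oxazoline) with SbF6 counterions (CH2Cl2, −20 °C to rt). This is the known enantioselective Diels–Alder reaction of N-enoyl oxazolidinones in a square-planar chelate, and the (R,R)-ligand leaves the same Cα-si face open. It should give the achiral-imide cycloadduct F5, and LiBH4 reduction as in step 9 leads to 14.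

**Step 14.**
- Risk: SN2 displacement at the neopentyl CH2, flanked by the substituted carbons C2 and C6, by a phenoxide that itself carries two ortho methoxy groups may be too slow. The oxyphosphonium intermediate would then be consumed by the hydrazide or simply persist.
- Fallback (sets out from 18 and 19, returns at 20): activation and displacement are separated. The alcohol is converted with Tf2O and 2,6-lutidine (CH2Cl2, −78 to 0 °C) to [(1R,2R,6R)-6-ethenyl-1,2-dimethyl-5-(propan-2-ylidene)cyclohexyl]methyl trifluoromethanesulfonate F6. This carries a smaller and far better leaving group and cannot eliminate because C1 has no hydrogen. It is displaced by the preformed caesium salt of 19 in DMF at 40–80 °C.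

**Step 10.**
- Risk: the trisubstituted alkene next to the quaternary carbon may bind the rhodium catalyst too slowly.
- Risk: isomerisation of the skipped diene, or delivery from the undesired face, may then compete.
- Fallback (sets out from 14, returns at 15): coordination control is replaced by radical, thermodynamically biased reduction. Manganese-catalysed hydrogen-atom-transfer hydrogenation (Mn(dpm)3, PhSiH3, t-BuOOH, i-PrOH, rt) puts H on the unhindered C3. The tertiary C2 radical should then be quenched to the more stable epimer. That epimer has the C2 methyl group equatorial in the chair in which the C6 substituent is axial, and this is the configuration of 15. The tetrasubstituted alkene offers no unhindered carbon for hydrogen-atom transfer and should react much more slowly.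

**Further compounds**

F1 | step 8 | 3-(bromoacetyl)-1,3-oxazolidin-2-one | O=C(CBr)N1CCOC1=O
F2 | step 8 | [2-oxo-2-(2-oxo-1,3-oxazolidin-3-yl)ethyl]triphenylphosphonium bromide | [Br-].O=C(C[P+](c1ccccc1)(c1ccccc1)c1ccccc1)N1CCOC1=O
F3 | step 8 | 3-[(triphenyl-λ5-phosphanylidene)acetyl]-1,3-oxazolidin-2-one | O=C(C=P(c1ccccc1)(c1ccccc1)c1ccccc1)N1CCOC1=O
F4 | step 8 | 3-(4-methylpenta-2,3-dienoyl)-1,3-oxazolidin-2-one | CC(C)=C=CC(=O)N1CCOC1=O
F5 | step 8 | 3-{[(1S,6R)-1-(tert-butyldimethylsilyloxymethyl)-1,2-dimethyl-5-(propan-2-ylidene)cyclohex-2-en-6-yl]carbonyl}-1,3-oxazolidin-2-one | CC(C)(C)[Si](C)(C)OC[C@]1(C)C(C)=CCC(=C(C)C)[C@H]1C(=O)N2CCOC2=O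
F6 | step 14 | [(1R,2R,6R)-6-ethenyl-1,2-dimethyl-5-(propan-2-ylidene)cyclohexyl]methyl trifluoromethanesulfonate | FC(F)(F)S(=O)(=O)OC[C@]1(C)[C@H](C)CCC(=C(C)C)[C@H]1C=C
F0 | step 10 | none | none
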